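## Retrosynthetic overview
1. No ring is formed. Ring A (3-methoxyphenyl), ring B (central) and ring C (4-hydroxyphenyl) are all bought, and only the two links between them are made.
2. The last step is one hydrogenation/hydrogenolysis of a stilbene benzhydrol O-benzyl ether. It delivers the ArCH2Ar link, the CH2CH2 link and the ring C phenol together.
3. The B–C link comes from addition of an aryl Grignard reagent to a ring B salicylaldehyde.
4. The OH/OMe difference on ring B comes from formyl-directed mono-demethylation of a symmetrical 2,6-dimethoxybenzaldehyde.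
5. The A–B link comes from Heck coupling of 4-bromo-2,6-dimethoxybenzaldehyde with 3-methoxystyrene, which is the first forward step.

Assumption: the target (C23H24O4) has no stereocentre and no stereogenic double bond, so it is achiral and needs no asymmetric step. The E-alkene and the racemic carbinol centre made on the way are both erased in step 4.

## Route

**Step 1**
Reactants: 1 4-bromo-2,6-dimethoxybenzaldehyde; 2 3-methoxystyrene (1-ethenyl-3-methoxybenzene)
Product: 3 2,6-dimethoxy-4-[(E)-2-(3-methoxyphenyl)ethenyl]benzaldehyde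
Conditions: Pd(OAc)2 (2 mol %), P(o-tol)3 (6 mol %), NaOAc (1.5 equiv), DMA, 120 °C, 12 h
Reagents that add atoms: none
Why: Mizoroki–Heck reaction, in which the C–Br bond para to the formyl group adds readily to zerovalent palladium, and syn insertion of the styrene followed by syn β-hydride elimination gives the E-stilbene without making a stereocentre.

**Step 2**
Reactants: 3 2,6-dimethoxy-4-[(E)-2-(3-methoxyphenyl)ethenyl]benzaldehyde
Product: 5 2-hydroxy-6-methoxy-4-[(E)-2-(3-methoxyphenyl)ethenyl]benzaldehyde, via dichloroboron chelate 4 (not isolated)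
Conditions: BCl3 (1.2 equiv, 1 M in CH2Cl2), CH2Cl2, −78 → 0 °C, 2 h; then H2O
Reagents that add atoms: boron trichloride, ClB(Cl)Cl (its B and Cl sit in 4 only; 5 gains nothing but H)
Why: Chelation-directed Lewis acid ether cleavage, in which BCl3 bound to the formyl oxygen reaches only an ortho methoxy group, and once the six-membered chelate 4 has formed, the second ortho ether and the remote ring A ether are left alone at low temperature.

**Step 3**
Reactants: 5 2-hydroxy-6-methoxy-4-[(E)-2-(3-methoxyphenyl)ethenyl]benzaldehyde; 6 4-(benzyloxy)phenylmagnesium bromide (sold as a THF solution)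
Product: 9 (±)-2-{[4-(benzyloxy)phenyl](hydroxy)methyl}-3-methoxy-5-[(E)-2-(3-methoxyphenyl)ethenyl]phenol, via bromomagnesium phenoxide 7 (not isolated), via bis(bromomagnesium) salt 8 (not isolated)
Conditions: 6 (2.5 equiv), THF, 0 °C → rt, 3 h; then sat. aq NH4Cl; used crude
Reagents that add atoms: none
Why: Grignard 1,2-addition, in which the first equivalent only deprotonates the phenol and the second adds to the aldehyde, giving a racemic carbinol centre that does not matter because step 4 erases it.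

**Step 4**
Reactants: 9 (±)-2-{[4-(benzyloxy)phenyl](hydroxy)methyl}-3-methoxy-5-[(E)-2-(3-methoxyphenyl)ethenyl]phenol
Product: 12 2-(4-hydroxybenzyl)-3-methoxy-5-[2-(3-methoxyphenyl)ethyl]phenol (IN0509), via saturated carbinol benzyl ether 10 (not isolated), via debenzylated carbinol 11 (not isolated)
Conditions: H2 (3 atm), 10% Pd/C, EtOH–AcOH 9:1, rt, 16 h
Reagents that add atoms: none
Why: Catalytic hydrogenation/hydrogenolysis, in which Pd/C saturates the stilbene, cleaves the O-benzyl ether and, helped by the acid and the ortho/para oxygen donors, cleaves the doubly benzylic C–OH bond, removing the only stereocentre while aryl methyl ethers and phenols survive.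

## Compound list
1 | 4-bromo-2,6-dimethoxybenzaldehyde | COc1cc(Br)cc(OC)c1C=O | starting material
2 | 3-methoxystyrene | COc1cccc(C=C)c1 | starting material
3 | 2,6-dimethoxy-4-[(E)-2-(3-methoxyphenyl)ethenyl]benzaldehyde | COc1cccc(/C=C/c2cc(OC)c(C=O)c(OC)c2)c1 | intermediate
4 | 2-(dichloroboryloxy)-6-methoxy-4-[(E)-2-(3-methoxyphenyl)ethenyl]benzaldehyde, boron also bound to the formyl oxygen (formed in the flask) | COc1cccc(/C=C/c2cc(OC)c(C=O)c(OB(Cl)Cl)c2)c1 | intermediate
5 | 2-hydroxy-6-methoxy-4-[(E)-2-(3-methoxyphenyl)ethenyl]benzaldehyde | COc1cccc(/C=C/c2cc(OC)c(C=O)c(O)c2)c1 | intermediate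
6 | 4-(benzyloxy)phenylmagnesium bromide | Br[Mg]c1ccc(OCc2ccccc2)cc1 | starting material
7 | bromomagnesium phenoxide of 5 (formed in the flask) | COc1cccc(/C=C/c2cc(OC)c(C=O)c(O[Mg]Br)c2)c1 | intermediate
8 | bis(bromomagnesium) alkoxide-phenoxide of 9, racemic (formed in the flask) | COc1cccc(/C=C/c2cc(OC)c(C(O[Mg]Br)c3ccc(OCc4ccccc4)cc3)c(O[Mg]Br)c2)c1 | intermediate
9 | (±)-2-{[4-(benzyloxy)phenyl](hydroxy)methyl}-3-methoxy-5-[(E)-2-(3-methoxyphenyl)ethenyl]phenol | COc1cccc(/C=C/c2cc(OC)c(C(O)c3ccc(OCc4ccccc4)cc3)c(O)c2)c1 | intermediate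
10 | (±)-2-{[4-(benzyloxy)phenyl](hydroxy)methyl}-3-methoxy-5-[2-(3-methoxyphenyl)ethyl]phenol (formed in the flask) | COc1cccc(CCc2cc(OC)c(C(O)c3ccc(OCc4ccccc4)cc3)c(O)c2)c1 | intermediate
11 | (±)-2-[hydroxy(4-hydroxyphenyl)methyl]-3-methoxy-5-[2-(3-methoxyphenyl)ethyl]phenol (formed in the flask) | COc1cccc(CCc2cc(OC)c(C(O)c3ccc(O)cc3)c(O)c2)c1 | intermediate
12 | 2-(4-hydroxybenzyl)-3-methoxy-5-[2-(3-methoxyphenyl)ethyl]phenol (IN0509, achiral) | COc1cccc(CCc2cc(O)c(Cc3ccc(O)cc3)c(OC)c2)c1 | target

## Step count and weak points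
Total step count: 4. Longest linear sequence: 4 (1 → 3 → 5 → 9 → 12).

**Step 4.** Three reductions are asked of one pot. The doubly benzylic C–OH cleavage may lag behind, or the acid-labile carbinol may self-condense. The fallback sets out from 9 and comes back at 12. The C–O bond is removed first by ionic hydrogenation (Et3SiH, CF3CO2H, CH2Cl2, −20 °C). This gives 2-[4-(benzyloxy)benzyl]-3-methoxy-5-[(E)-2-(3-methoxyphenyl)ethenyl]phenol F1. A neutral hydrogenation (H2, 10% Pd/C, EtOAc, rt) then has only the easy tasks left. It passes through 2-[4-(benzyloxy)benzyl]-3-methoxy-5-[2-(3-methoxyphenyl)ethyl]phenol F2 to 12.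

**Step 3.** The aldehyde is flanked on both sides and is deactivated as its magnesium phenoxide, and the ortho-hydroxy carbinol 9 is fragile. The fallback sets out from 5 and comes back at 11.
- Compound 5 is capped with BnBr and K2CO3 in DMF to give 2-(benzyloxy)-6-methoxy-4-[(E)-2-(3-methoxyphenyl)ethenyl]benzaldehyde F3.
- F3 is a normally electrophilic aldehyde and needs only 1.2 equiv of 6. It gives the bromomagnesium alkoxide F4.
- After NH4Cl, F4 gives the chromatography-stable (±)-[4-(benzyloxy)phenyl]{2-(benzyloxy)-6-methoxy-4-[(E)-2-(3-methoxyphenyl)ethenyl]phenyl}methanol F5.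
- Under the conditions of step 4, F5 goes through (±)-[4-(benzyloxy)phenyl]{2-(benzyloxy)-6-methoxy-4-[2-(3-methoxyphenyl)ethyl]phenyl}methanol F6 to 11, and from there to 12.

**Step 2.** The risks are double demethylation or damage to the stilbene by the Lewis acid. The fallback sets out from 1 and comes back at 5. The order of bond making is swapped, so that BCl3 meets neither the alkene nor the ring A ether. Compound 1 with BCl3 in CH2Cl2 gives the dichloroboron chelate F7, and after water 4-bromo-2-hydroxy-6-methoxybenzaldehyde F8. Heck coupling of F8 with 2 then gives 5 directly. It uses Pd(OAc)2, P(o-tol)3, NaOAc and DMA; NaOAc is too weak a base to form much phenoxide.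

## Further compounds
F1 | step 4 | 2-[4-(benzyloxy)benzyl]-3-methoxy-5-[(E)-2-(3-methoxyphenyl)ethenyl]phenol | COc1cccc(/C=C/c2cc(O)c(Cc3ccc(OCc4ccccc4)cc3)c(OC)c2)c1
F2 | step 4 | 2-[4-(benzyloxy)benzyl]-3-methoxy-5-[2-(3-methoxyphenyl)ethyl]phenol | COc1cccc(CCc2cc(O)c(Cc3ccc(OCc4ccccc4)cc3)c(OC)c2)c1
F3 | step 3 | 2-(benzyloxy)-6-methoxy-4-[(E)-2-(3-methoxyphenyl)ethenyl]benzaldehyde | COc1cccc(/C=C/c2cc(OC)c(C=O)c(OCc3ccccc3)c2)c1
F4 | step 3 | bromomagnesium alkoxide (of F5, racemic) | COc1cccc(/C=C/c2cc(OC)c(C(O[Mg]Br)c3ccc(OCc4ccccc4)cc3)c(OCc5ccccc5)c2)c1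
F5 | step 3 | (±)-[4-(benzyloxy)phenyl]{2-(benzyloxy)-6-methoxy-4-[(E)-2-(3-methoxyphenyl)ethenyl]phenyl}methanol | COc1cccc(/C=C/c2cc(OC)c(C(O)c3ccc(OCc4ccccc4)cc3)c(OCc5ccccc5)c2)c1
F6 | step 3 | (±)-[4-(benzyloxy)phenyl]{2-(benzyloxy)-6-methoxy-4-[2-(3-methoxyphenyl)ethyl]phenyl}methanol | COc1cccc(CCc2cc(OC)c(C(O)c3ccc(OCc4ccccc4)cc3)c(OCc5ccccc5)c2)c1
F7 | step 2 | dichloroboron chelate (4-bromo-2-(dichloroboryloxy)-6-methoxybenzaldehyde) | COc1cc(Br)cc(OB(Cl)Cl)c1C=O
F8 | step 2 | 4-bromo-2-hydroxy-6-methoxybenzaldehyde | COc1cc(Br)cc(O)c1C=O
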